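Readings and results were computed on assumed constants, and the scatter is random.

Which way of charging gives the most target at the end: starting material fed, second substrate fed or portioned, or both substrates together at the start? I have to choose one recipe for the next batch.

in all of them: enzyme 0.0012 mol%

| flask | starting material | second substrate | remark | time |
|---|---|---|---|---|
| green | 0.053 M | 1 equiv | run made earlier |  |
| grey | 0.053 M | 0.50 equiv | run made earlier |  |
| red | 0.053 M | 0.75 equiv | run made earlier |  |
| ochre | 0.026 M | 1 equiv | run made earlier |  |
| Sunday's | 0.053 M (fed, over 20 min) | 1.00 equiv | all else is in the flask from the start; the feed brings no volume worth counting | 25 min |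
| Monday's | 0.053 M | 1.00 equiv (fed, over 20 min) | all else is in the flask from the start; the feed brings no volume worth counting | 25 min |
| Friday's | 0.053 M | 1.00 equiv (in portions, 3, over 20 min) | first portion at the start, last at 20 min | 25 min |
| Thursday's | 0.053 M | 1.00 equiv | everything together at the start | 25 min |

- the best flask by amount of target, in percent of the starting material charged; "all alike" if 1.5 percentage points covers them all (Sunday's / Monday's / Friday's / Thursday's / all alike)
- amount of target at the end, in percent of the starting material charged, Sunday's
- amount of target at the end, in percent of the starting material charged, Monday's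
- amount of target at the end, in percent of the starting material charged, Friday's
- amount of target at the end, in percent of the starting material charged, Thursday's

- green (time / min: target / %, starting material / %): 4.00: 38.1, 58.7; 8.00: 61.9, 29.4; 10.0: 68.5, 20.5; 15.0: 78.5, 9.1; 20.0: 84.1, 3.7; 25.0: 85.8, 0.9
- grey (time / min: target / %, starting material / %): 0.833: 9.6, 90.4; 2.50: 22.6, 70.3; 4.00: 35.5, 57.7; 6.00: 45.3, 44.1; 10.0: 50.2, 37.6; 12.0: 48.3, 35.8; 15.0: 48.6, 34.7
- red (time / min: target / %, starting material / %): 1.33: 12.6, 83.3; 2.00: 20.1, 76.7; 3.00: 26.4, 65.1; 4.00: 35.7, 57.6; 6.00: 50.7, 41.1; 10.0: 66.0, 20.0; 15.0: 72.4, 13.4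
- ochre (time / min: target / %, starting material / %): 1.33: 7.1, 87.1; 2.50: 14.2, 79.7; 4.00: 23.5, 69.0; 8.00: 42.1, 47.2; 15.0: 61.5, 22.1

(each reading ± 1 percentage point)



I choose by counting half-lives. In the green run the starting material falls from 58.7% at 4.00 min to 29.4% at 8.00 min, which reads as 4.01 min for the working half-life, the time in which a flask at this [enzyme], with second substrate present, halves the starting material standing in it (a pseudo-first-order half-life). The ochre run, at half the [enzyme] but with [starting material] and [second substrate] halved as well, reads slower, at 6.70 min, so I let this half-life lengthen as [enzyme] falls, knowing that the ochre run changes all of these together.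

A feed ending at 20 min leaves a tail of 5.00 min, which is 1.25 half-lives, whereas Thursday's flask, charged at the start, has 6.23. By my reckoning, steady feeding holds about 28.9% of the charge as starting material in Sunday's flask when the feed stops, and the tail brings that down to 12.2%. In Monday's and Friday's flasks the last second substrate goes in at 20 min, which leaves them the same tail. So I charge Thursday's recipe and leave out the feeds and the portions.

The forecast also names Thursday's, with 78% for Sunday's, 76% for Monday's, 73% for Friday's and 86% for Thursday's, on the ground that “Feeding either substrate leaves starting material unreacted longer”. For Sunday's it has about 11 left unreacted, where my reckoning has 12.2%.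

The flasks give 79.5% for Sunday's, 77.7% for Monday's, 73.8% for Friday's and 85.5% for Thursday's, so Thursday's is best.

    starting material ⇌ dormant form (K = 2.40, k = 0.0210 min⁻¹)
    ternary complex → enzyme + target (k = 19000 min⁻¹)
    ternary complex → spent catalyst (k = 0.0150 min⁻¹)
    second substrate + starting complex ⇌ ternary complex (K = 450 M⁻¹, k = 2.20 × 10⁵ M⁻¹ s⁻¹)
    starting material + target → side product (k = 0.0860 M⁻¹ min⁻¹)
    starting material + enzyme ⇌ starting complex (K = 150 M⁻¹, k = 3.50 × 10⁵ M⁻¹ min⁻¹)

In Friday's flask at 25.0 min, the half-life of second substrate, counting the forward step of second substrate + starting complex to ternary complex alone, is 6.3 min, longer than the tail and than my working half-life of starting material. Friday's ends with 25% of its second substrate unbound. Take Friday's recipe with 0.0048 mol% of enzyme: if my half-life goes inversely with [enzyme], it becomes 1.00 min, so the tail counts 5.00 half-lives. The computed flask gives 81.5% with 0.417% starting material left, which is 8.5 percentage points above the forecast's 73% for Friday's at 0.0012 mol%, so an enzyme change of that size is what it takes for that number to stop holding.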